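**Strategy**

The oxolane is disconnected at O1–C5 and C5–CH2Ar. The feature exploited is that C5 of the tetrahydrofuran ring (O1, C2 aryl, C3 CH2OH, C4 OH, C5) carries both the ring oxygen and the 4-hydroxy-3-methoxybenzyl carbon. A copper carbenoid generated at C5 of an acyclic diazoketone is trapped by the benzylic ether oxygen on C2; the five-membered oxonium ylide then hands its O-arylmethyl group to C5, so one operation closes the ring, makes both bonds and leaves a C4 ketone for hydroxyl-directed reduction. The precursor is a 1-diazo-4-aryl-4-(arylmethoxy)-3-(silyloxymethyl)butan-2-one whose 4-aryl group is the finished cis-dihydrobenzofuran, itself made by rhodium carbenoid C–H insertion.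

Key step: step 15

**Remarks**

- Stereochemistry read from the target SMILES: the dihydrobenzofuran is 2,3-cis (2R,3R); the oxolane is 2,3-trans, 3,4-trans, 4,5-cis, (2S,3S,4S,5S) with the ring numbered O1, C2 (aryl), C3, C4, C5 (benzyl). This numbering is used for all oxolane compounds below.
- The cis-dihydrobenzofuran is epimerisable, so it sees no strong acid or base once formed, and the phenols are freed only in the last, neutral step.
- Both primary alcohols are carried as triisopropylsilyl ethers and only the two phenols as benzyl ethers. One fluoride step then frees both alcohols, and the final hydrogenolysis has only aryl benzyl ethers to cleave.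
- Abbreviations: TIPS = triisopropylsilyl. BMB = 4-(benzyloxy)-3-methoxybenzyl. DHB = (2R,3R)-2-[4-(benzyloxy)-3-methoxyphenyl]-7-methoxy-3-(TIPS-oxymethyl)-2,3-dihydro-1-benzofuran-5-yl (2,3-cis). Rh2(S-PTTL)4 = dirhodium tetrakis[N-phthaloyl-(S)-tert-leucinate]. Cu(hfacac)2 = copper bis(hexafluoroacetylacetonate), divalent copper. (S)-TRIP = (S)-3,3'-bis(2,4,6-triisopropylphenyl)-1,1'-binaphthyl-2,2'-diyl hydrogen phosphate.
- Compounds 1, 3 and 5 are commercial.

**Route**

Step 1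
Reactants: 1 4-(benzyloxy)-3-methoxybenzyl alcohol
Product: 2 4-(benzyloxy)-3-methoxybenzyl bromide (BMB bromide)
Conditions: PBr3 (0.4 equiv), Et2O, 0 °C; used crude
Reagents that add atoms: phosphorus tribromide, BrP(Br)Br
Why: Standard conversion of a primary benzylic alcohol into its bromide (phosphite ester, then SN2 by bromide), which leaves the aryl benzyl ether untouched at 0 °C.

Step 2
Reactants: 3 5-iodovanillin (4-hydroxy-3-iodo-5-methoxybenzaldehyde); 2 BMB bromide
Product: 4 4-(BMB-oxy)-3-iodo-5-methoxybenzaldehyde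
Conditions: K2CO3, DMF, rt
Reagents that add atoms: none
Why: Williamson ether synthesis on an acidic phenol with a reactive benzylic bromide, installing the arylmethyl ether whose CH2 later becomes C2 of the dihydrobenzofuran.

Step 3
Reactants: 5 propargyl alcohol
Product: 6 triisopropyl(prop-2-yn-1-yloxy)silane
Conditions: TIPSCl, imidazole, CH2Cl2, rt
Reagents that add atoms: triisopropylsilyl chloride, CC(C)[Si](Cl)(C(C)C)C(C)C
Why: Routine silylation of a primary alcohol, the bulky silyl group being chosen because its oxygen must later stay out of the carbenoid chemistry of step 15.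

Step 4
Reactants: 6 triisopropyl(prop-2-yn-1-yloxy)silane
Product: 7 2-[(E)-3-(TIPS-oxy)prop-1-en-1-yl]-4,4,5,5-tetramethyl-1,3,2-dioxaborolane
Conditions: pinacolborane, Cp2Zr(H)Cl (5 mol %), Et3N (10 mol %), neat, 60 °C
Reagents that add atoms: pinacolborane, CC1(C)OBOC1(C)C
Why: Zirconium-catalysed hydroboration of a terminal alkyne, a syn addition with boron at the terminal carbon that gives only the (E)-alkenylboronate.

Step 5
Reactants: 7 2-[(E)-3-(TIPS-oxy)prop-1-en-1-yl]-4,4,5,5-tetramethyl-1,3,2-dioxaborolane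
Product: 8 2-[(E)-4-(TIPS-oxy)but-2-en-1-yl]-4,4,5,5-tetramethyl-1,3,2-dioxaborolane
Conditions: BrCH2Cl, n-BuLi, THF, −78 °C to rt
Reagents that add atoms: bromochloromethane, ClCBr
Why: Matteson homologation, in which LiCH2Cl made in the flask adds to boron and the alkenyl group undergoes 1,2-migration with loss of chloride, inserting one CH2 with retention of the E geometry.

Step 6
Reactants: 4 4-(BMB-oxy)-3-iodo-5-methoxybenzaldehyde; 8 (E)-allylboronate
Product: 10 (1S,2R)-1-[4-(BMB-oxy)-3-iodo-5-methoxyphenyl]-2-(TIPS-oxymethyl)but-3-en-1-ol, via pinacol borate ester 9 (not isolated)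
Conditions: (S)-TRIP (5 mol %), 4 Å molecular sieves, toluene, −30 to 0 °C; aq. NaHCO3 work-up
Reagents that add atoms: none
Why: Chiral phosphoric acid-catalysed allylboration through a closed six-membered chair transition state, in which the equatorial E γ-substituent gives the 1,2-anti product and the (S)-acid, hydrogen-bonded to the boronate oxygen and the formyl hydrogen, is expected by analogy with simple aryl aldehydes to direct attack to the Si face (1S,2R).

Step 7
Reactants: 10 (1S,2R)-homoallylic alcohol; 2 BMB bromide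
Product: 11 2-(BMB-oxy)-5-[(1S,2R)-1-(BMB-oxy)-2-(TIPS-oxymethyl)but-3-en-1-yl]-1-iodo-3-methoxybenzene
Conditions: NaH, Bu4NI (cat.), THF–DMF, 0 °C to rt
Reagents that add atoms: none
Why: Williamson etherification of the secondary benzylic alkoxide under iodide catalysis, run with base so that the electron-rich benzylic carbinol cannot ionise, the primary silyl ether having no driving force to migrate to the hindered secondary oxygen.

Step 8
Reactants: 11 bis-ether aryl iodide
Product: 12 methyl 2-{2-(BMB-oxy)-5-[(1S,2R)-1-(BMB-oxy)-2-(TIPS-oxymethyl)but-3-en-1-yl]-3-methoxyphenyl}-2-diazoacetate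
Conditions: methyl diazoacetate (2 equiv), Pd(PPh3)4 (5 mol %), Ag2CO3 (0.5 equiv), Et3N (1.3 equiv), toluene, rt
Reagents that add atoms: methyl diazoacetate, COC(=O)C=[N+]=[N-]
Why: Palladium-catalysed cross-coupling of an aryl iodide with an acceptor diazoacetate (oxidative addition, base- and silver-assisted palladation of the diazo C–H, reductive elimination), which at room temperature keeps the diazo group and leaves alkene, ethers and silyl ether untouched.

Step 9
Reactants: 12 aryl diazoacetate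
Product: 13 methyl (2R,3S)-2-[4-(benzyloxy)-3-methoxyphenyl]-5-[(1S,2R)-1-(BMB-oxy)-2-(TIPS-oxymethyl)but-3-en-1-yl]-7-methoxy-2,3-dihydro-1-benzofuran-3-carboxylate (2,3-cis)
Conditions: Rh2(S-PTTL)4 (1 mol %), toluene, −60 °C, high dilution
Reagents that add atoms: none
Why: Enantioselective intramolecular 1,5 C–H insertion of a donor/acceptor rhodium carbenoid into the ether-activated benzylic C–H bond, where the concerted insertion gives the kinetic 2,3-cis ester and the chiral carboxylate ligands select the enantiotopic hydrogen, the S-configured catalyst being expected by analogy with simpler 2-(benzyloxy)aryl diazoacetates to give the 2R series.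

Step 10
Reactants: 13 cis ester
Product: 14 {(2R,3R)-2-[4-(benzyloxy)-3-methoxyphenyl]-5-[(1S,2R)-1-(BMB-oxy)-2-(TIPS-oxymethyl)but-3-en-1-yl]-7-methoxy-2,3-dihydro-1-benzofuran-3-yl}methanol
Conditions: i-Bu2AlH (3 equiv), CH2Cl2, −78 °C; Rochelle salt work-up
Reagents that add atoms: none
Why: Ester reduction with a non-basic aluminium hydride at low temperature, so that C3 of the cis-dihydrobenzofuran (benzylic and α to the ester) is not deprotonated and stays cis.

Step 11
Reactants: 14 primary alcohol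
Product: 15 (3R,4S)-4-DHB-4-(BMB-oxy)-3-(TIPS-oxymethyl)but-1-ene
Conditions: TIPSCl, imidazole, DMF, rt
Reagents that add atoms: triisopropylsilyl chloride, CC(C)[Si](Cl)(C(C)C)C(C)C
Why: Routine silylation of the only free hydroxyl, giving a second silyl ether that is released together with the first one in step 16.

Step 12
Reactants: 15 terminal alkene
Product: 17 (2R,3S)-3-DHB-3-(BMB-oxy)-2-(TIPS-oxymethyl)propanal, via vicinal diol 16 (not isolated)
Conditions: OsO4 (2 mol %), NaIO4 (4 equiv), 2,6-lutidine, dioxane–H2O (3:1), rt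
Reagents that add atoms: osmium tetroxide (catalytic oxygen carrier), O=[Os](=O)(=O)=O; sodium periodate, [Na+].[O-]I(=O)(=O)=O
Why: Lemieux–Johnson oxidative cleavage (dihydroxylation, then periodate glycol cleavage) removes the terminal CH2 under near-neutral conditions that spare the electron-rich arenes, and the aldehyde is used at once to protect its α-stereocentre.

Step 13
Reactants: 17 aldehyde
Product: 18 (2R,3S)-3-DHB-3-(BMB-oxy)-2-(TIPS-oxymethyl)propanoic acid
Conditions: NaClO2, NaH2PO4, 2-methylbut-2-ene, t-BuOH–H2O, 0 °C to rt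
Reagents that add atoms: sodium chlorite, [Na+].[O-]Cl=O
Why: Pinnick oxidation at about pH 4, with the alkene scavenger removing hypochlorous acid before it can chlorinate the electron-rich rings and without epimerising the α-carbon.

Step 14
Reactants: 18 carboxylic acid
Product: 20 (3R,4S)-1-diazo-4-DHB-4-(BMB-oxy)-3-(TIPS-oxymethyl)butan-2-one, via isobutyl carbonic mixed anhydride 19 (not isolated)
Conditions: i-BuOCOCl, Et3N, THF, −20 °C; then CH2N2, Et2O, 0 °C to rt
Reagents that add atoms: diazomethane, C=[N+]=[N-]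
Why: Acylation of diazomethane by a mixed carbonic anhydride (the first stage of an Arndt–Eistert sequence) gives the α-diazoketone under conditions too mild to epimerise the α-carbon or eliminate the β-alkoxy group.

Step 15
Reactants: 20 (3R,4S)-1-diazo-4-DHB-4-(BMB-oxy)-3-(TIPS-oxymethyl)butan-2-one
Product: 22 (2S,3R,5S)-2-DHB-5-BMB-3-(TIPS-oxymethyl)tetrahydrofuran-4-one (2,3-trans, 2,5-cis), via 2,5-trans ketone 21 (not isolated)
Conditions: Cu(hfacac)2 (10 mol %), CH2Cl2, reflux, slow addition of 20; then DBU (0.1 equiv), 0 °C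
Reagents that add atoms: none
Why: Cu(hfacac)2 decomposes the diazoketone to an electrophilic copper carbenoid at C5, a lone pair of the C2 ether oxygen adds to it to give a five-membered oxonium ylide, and homolysis of the O1–CH2Ar bond followed by recombination of the radical pair inside the solvent cage (Stevens [1,2]-shift) forms C5–CH2Ar and leaves the ketone at C4. The closest known reaction type is the copper- or rhodium-catalysed conversion of 4-benzyloxy-1-diazobutan-2-ones into 2-benzyltetrahydrofuran-3-ones. The single ring closes through the O1–C5 bond, by attack of O1 on the carbenoid carbon in a formal 5-exo mode. C5 is the only new stereocentre: the shift is expected to place the benzyl group at least partly anti to the C2 aryl group (21), so the configuration is set under thermodynamic control, with DBU epimerising the α-alkoxy ketone to 22, in which the C2 aryl, C3 silyloxymethyl and C5 benzyl groups can all be pseudo-equatorial (2,5-cis, 3,5-trans), while C2 and C3 are carried through unchanged. The step needs capture at O1 in preference to the silyl ether oxygen (which could also close a five-membered ylide) and to Buchner-type addition to the C2 aryl ring, and then exocyclic [1,2]-shift in preference to [1,4]-shift or cleavage of the endocyclic benzylic C2–O1 bond; this is secured by the bulky, weakly basic TIPS ether oxygen, by the absence of any C–H bond in a 1,5-relationship to the carbenoid, by the ylide-selective copper catalyst and by the unstrained, radical-stabilising electron-rich benzyl group on O1.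

Step 16
Reactants: 22 (2S,3R,5S)-ketone
Product: 23 (2S,3R,5S)-2-{(2R,3R)-2-[4-(benzyloxy)-3-methoxyphenyl]-3-(hydroxymethyl)-7-methoxy-2,3-dihydro-1-benzofuran-5-yl}-5-BMB-3-(hydroxymethyl)tetrahydrofuran-4-one
Conditions: HF·pyridine, pyridine, THF, 0 °C to rt (polypropylene vessel)
Reagents that add atoms: none
Why: Fluoride cleavage of both primary silyl ethers under buffered, weakly acidic conditions, chosen over basic Bu4NF so that the β-hydroxy ketone formed cannot undergo retro-aldol loss of formaldehyde, β-elimination or epimerisation.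

Step 17
Reactants: 23 keto diol
Product: 24 (2S,3S,4S,5S)-2-{(2R,3R)-2-[4-(benzyloxy)-3-methoxyphenyl]-3-(hydroxymethyl)-7-methoxy-2,3-dihydro-1-benzofuran-5-yl}-5-BMB-3-(hydroxymethyl)tetrahydrofuran-4-ol
Conditions: Me4NBH(OAc)3 (5 equiv), MeCN–AcOH (1:1), −30 °C
Reagents that add atoms: none
Why: Hydroxyl-directed (Evans–Saksena) reduction, in which the C3 hydroxymethyl group exchanges onto boron and delivers hydride intramolecularly to the face of the C4 carbonyl on which it sits, so the new hydroxyl is trans to C3–CH2OH and cis to the C5 benzyl group (4S).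

Step 18
Reactants: 24 bis(benzyl ether) triol
Product: 25 (2S,3S,4S,5S)-2-[(2R,3R)-2-(4-hydroxy-3-methoxyphenyl)-3-(hydroxymethyl)-7-methoxy-2,3-dihydro-1-benzofuran-5-yl]-5-(4-hydroxy-3-methoxybenzyl)-3-(hydroxymethyl)tetrahydrofuran-4-ol (target)
Conditions: H2 (1 atm), 10% Pd/C, EtOAc, rt, stopped at full conversion
Reagents that add atoms: none
Why: Hydrogenolysis of the two aryl benzyl ethers, which cleave much faster than the cyclic benzylic C–O bonds of the dihydrobenzofuran and the oxolane, under neutral conditions so that the cis-dihydrobenzofuran with its free 4-hydroxyphenyl group is not epimerised.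

**Compound list**

1 | 4-(benzyloxy)-3-methoxybenzyl alcohol | COc1cc(CO)ccc1OCc1ccccc1 | starting material
2 | 4-(benzyloxy)-3-methoxybenzyl bromide (BMB bromide) | COc1cc(CBr)ccc1OCc1ccccc1 | intermediate
3 | 5-iodovanillin (4-hydroxy-3-iodo-5-methoxybenzaldehyde) | COc1cc(C=O)cc(I)c1O | starting material
4 | 4-(BMB-oxy)-3-iodo-5-methoxybenzaldehyde | COc1cc(C=O)cc(I)c1OCc1ccc(OCc2ccccc2)c(OC)c1 | intermediate
5 | propargyl alcohol (prop-2-yn-1-ol) | C#CCO | starting material
6 | triisopropyl(prop-2-yn-1-yloxy)silane | C#CCO[Si](C(C)C)(C(C)C)C(C)C | intermediate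
7 | 2-[(E)-3-(TIPS-oxy)prop-1-en-1-yl]-4,4,5,5-tetramethyl-1,3,2-dioxaborolane | CC(C)[Si](OC/C=C/B1OC(C)(C)C(C)(C)O1)(C(C)C)C(C)C | intermediate
8 | 2-[(E)-4-(TIPS-oxy)but-2-en-1-yl]-4,4,5,5-tetramethyl-1,3,2-dioxaborolane | CC(C)[Si](OC/C=C/CB1OC(C)(C)C(C)(C)O1)(C(C)C)C(C)C | intermediate
9 | O-(4,4,5,5-tetramethyl-1,3,2-dioxaborolan-2-yl) ether of 10 (pinacol borate ester) | CC1(C)OB(O[C@H](c2cc(OC)c(OCc3ccc(OCc4ccccc4)c(OC)c3)c(I)c2)[C@@H](CO[Si](C(C)C)(C(C)C)C(C)C)C=C)OC1(C)C | intermediate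
10 | (1S,2R)-1-[4-(BMB-oxy)-3-iodo-5-methoxyphenyl]-2-(TIPS-oxymethyl)but-3-en-1-ol | O[C@H](c1cc(OC)c(OCc2ccc(OCc3ccccc3)c(OC)c2)c(I)c1)[C@@H](CO[Si](C(C)C)(C(C)C)C(C)C)C=C | intermediate
11 | 2-(BMB-oxy)-5-[(1S,2R)-1-(BMB-oxy)-2-(TIPS-oxymethyl)but-3-en-1-yl]-1-iodo-3-methoxybenzene | COc1cc(CO[C@H](c2cc(OC)c(OCc3ccc(OCc4ccccc4)c(OC)c3)c(I)c2)[C@@H](CO[Si](C(C)C)(C(C)C)C(C)C)C=C)ccc1OCc1ccccc1 | intermediate
12 | methyl 2-{2-(BMB-oxy)-5-[(1S,2R)-1-(BMB-oxy)-2-(TIPS-oxymethyl)but-3-en-1-yl]-3-methoxyphenyl}-2-diazoacetate | COc1cc(CO[C@H](c2cc(OC)c(OCc3ccc(OCc4ccccc4)c(OC)c3)c(c2)C(=[N+]=[N-])C(=O)OC)[C@@H](CO[Si](C(C)C)(C(C)C)C(C)C)C=C)ccc1OCc1ccccc1 | intermediate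
13 | methyl (2R,3S)-2-[4-(benzyloxy)-3-methoxyphenyl]-5-[(1S,2R)-1-(BMB-oxy)-2-(TIPS-oxymethyl)but-3-en-1-yl]-7-methoxy-2,3-dihydro-1-benzofuran-3-carboxylate (cis) | COc1cc(CO[C@H](c3cc(OC)c4c(c3)[C@H](C(=O)OC)[C@H](c3ccc(OCc5ccccc5)c(OC)c3)O4)[C@@H](CO[Si](C(C)C)(C(C)C)C(C)C)C=C)ccc1OCc1ccccc1 | intermediate
14 | {(2R,3R)-2-[4-(benzyloxy)-3-methoxyphenyl]-5-[(1S,2R)-1-(BMB-oxy)-2-(TIPS-oxymethyl)but-3-en-1-yl]-7-methoxy-2,3-dihydro-1-benzofuran-3-yl}methanol (cis) | COc1cc(CO[C@H](c3cc(OC)c4c(c3)[C@H](CO)[C@H](c3ccc(OCc5ccccc5)c(OC)c3)O4)[C@@H](CO[Si](C(C)C)(C(C)C)C(C)C)C=C)ccc1OCc1ccccc1 | intermediate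
15 | (3R,4S)-4-DHB-4-(BMB-oxy)-3-(TIPS-oxymethyl)but-1-ene | COc1cc(CO[C@H](c3cc(OC)c4c(c3)[C@H](CO[Si](C(C)C)(C(C)C)C(C)C)[C@H](c3ccc(OCc5ccccc5)c(OC)c3)O4)[C@@H](CO[Si](C(C)C)(C(C)C)C(C)C)C=C)ccc1OCc1ccccc1 | intermediate
16 | (3S,4S)-4-DHB-4-(BMB-oxy)-3-(TIPS-oxymethyl)butane-1,2-diol (mixture of C2 epimers) | COc1cc(CO[C@H](c3cc(OC)c4c(c3)[C@H](CO[Si](C(C)C)(C(C)C)C(C)C)[C@H](c3ccc(OCc5ccccc5)c(OC)c3)O4)[C@@H](CO[Si](C(C)C)(C(C)C)C(C)C)C(O)CO)ccc1OCc1ccccc1 | intermediate
17 | (2R,3S)-3-DHB-3-(BMB-oxy)-2-(TIPS-oxymethyl)propanal | COc1cc(CO[C@H](c3cc(OC)c4c(c3)[C@H](CO[Si](C(C)C)(C(C)C)C(C)C)[C@H](c3ccc(OCc5ccccc5)c(OC)c3)O4)[C@@H](CO[Si](C(C)C)(C(C)C)C(C)C)C=O)ccc1OCc1ccccc1 | intermediate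
18 | (2R,3S)-3-DHB-3-(BMB-oxy)-2-(TIPS-oxymethyl)propanoic acid | COc1cc(CO[C@H](c3cc(OC)c4c(c3)[C@H](CO[Si](C(C)C)(C(C)C)C(C)C)[C@H](c3ccc(OCc5ccccc5)c(OC)c3)O4)[C@@H](CO[Si](C(C)C)(C(C)C)C(C)C)C(=O)O)ccc1OCc1ccccc1 | intermediate
19 | mixed anhydride of 18 with isobutyl hydrogen carbonate | COc1cc(CO[C@H](c3cc(OC)c4c(c3)[C@H](CO[Si](C(C)C)(C(C)C)C(C)C)[C@H](c3ccc(OCc5ccccc5)c(OC)c3)O4)[C@@H](CO[Si](C(C)C)(C(C)C)C(C)C)C(=O)OC(=O)OCC(C)C)ccc1OCc1ccccc1 | intermediate
20 | (3R,4S)-1-diazo-4-DHB-4-(BMB-oxy)-3-(TIPS-oxymethyl)butan-2-one | COc1cc(CO[C@H](c3cc(OC)c4c(c3)[C@H](CO[Si](C(C)C)(C(C)C)C(C)C)[C@H](c3ccc(OCc5ccccc5)c(OC)c3)O4)[C@@H](CO[Si](C(C)C)(C(C)C)C(C)C)C(=O)C=[N+]=[N-])ccc1OCc1ccccc1 | intermediate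
21 | (2S,3R,5R)-2-DHB-5-BMB-3-(TIPS-oxymethyl)tetrahydrofuran-4-one (2,3-trans, 2,5-trans) | COc1cc(C[C@H]2O[C@H](c3cc(OC)c4c(c3)[C@H](CO[Si](C(C)C)(C(C)C)C(C)C)[C@H](c3ccc(OCc5ccccc5)c(OC)c3)O4)[C@@H](CO[Si](C(C)C)(C(C)C)C(C)C)C2=O)ccc1OCc1ccccc1 | intermediate
22 | (2S,3R,5S)-2-DHB-5-BMB-3-(TIPS-oxymethyl)tetrahydrofuran-4-one (2,3-trans, 2,5-cis) | COc1cc(C[C@@H]2O[C@H](c3cc(OC)c4c(c3)[C@H](CO[Si](C(C)C)(C(C)C)C(C)C)[C@H](c3ccc(OCc5ccccc5)c(OC)c3)O4)[C@@H](CO[Si](C(C)C)(C(C)C)C(C)C)C2=O)ccc1OCc1ccccc1 | intermediate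
23 | (2S,3R,5S)-2-{(2R,3R)-2-[4-(benzyloxy)-3-methoxyphenyl]-3-(hydroxymethyl)-7-methoxy-2,3-dihydro-1-benzofuran-5-yl}-5-BMB-3-(hydroxymethyl)tetrahydrofuran-4-one | COc1cc(C[C@@H]2O[C@H](c3cc(OC)c4c(c3)[C@H](CO)[C@H](c3ccc(OCc5ccccc5)c(OC)c3)O4)[C@@H](CO)C2=O)ccc1OCc1ccccc1 | intermediate
24 | (2S,3S,4S,5S)-2-{(2R,3R)-2-[4-(benzyloxy)-3-methoxyphenyl]-3-(hydroxymethyl)-7-methoxy-2,3-dihydro-1-benzofuran-5-yl}-5-BMB-3-(hydroxymethyl)tetrahydrofuran-4-ol | COc1cc(C[C@@H]2O[C@H](c3cc(OC)c4c(c3)[C@H](CO)[C@H](c3ccc(OCc5ccccc5)c(OC)c3)O4)[C@@H](CO)[C@@H]2O)ccc1OCc1ccccc1 | intermediate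
25 | (2S,3S,4S,5S)-2-[(2R,3R)-2-(4-hydroxy-3-methoxyphenyl)-3-(hydroxymethyl)-7-methoxy-2,3-dihydro-1-benzofuran-5-yl]-5-(4-hydroxy-3-methoxybenzyl)-3-(hydroxymethyl)tetrahydrofuran-4-ol | COc1cc(C[C@@H]2O[C@H](c3cc(OC)c4c(c3)[C@H](CO)[C@H](c3ccc(O)c(OC)c3)O4)[C@@H](CO)[C@@H]2O)ccc1O | target

**Totals**

Total step count: 18.
Longest linear sequence: 16 steps (5 → 6 → 7 → 8 → 10 → 11 → 12 → 13 → 14 → 15 → 17 → 18 → 20 → 22 → 23 → 24 → 25); 14 steps when counted from 5-iodovanillin 3.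

**Steps most likely to fail, with fallbacks**

1. Step 15 (key step). The carbenoid may be diverted before it reaches O1 (capture by the silyl ether oxygen, addition to the electron-rich C2 aryl ring, dimerisation). The ylide may rearrange by [1,4]-shift or leak benzyl radicals out of the solvent cage. The C5 equilibration may stall or be accompanied by β-elimination. The fallback sets out from 20 and returns to 22, using the diazoketone as an electrophile and not as a carbene source. HBr in Et2O at −20 °C converts 20 into the bromomethyl ketone (3R,4S)-1-bromo-4-DHB-4-(BMB-oxy)-3-(TIPS-oxymethyl)butan-2-one F1. On warming in MeCN over NaHCO3 the ether oxygen displaces bromide (5-exo-tet) and the oxonium ion sheds its electron-rich benzyl group as bromide 2, giving the C5-unsubstituted ketone (2S,3R)-2-DHB-3-(TIPS-oxymethyl)tetrahydrofuran-4-one F2. Aldol condensation at its only α-methylene with commercial 4-(benzyloxy)-3-methoxybenzaldehyde (pyrrolidine, MeOH, rt) gives the benzylidene ketone (2S,3R,5Z)-5-[4-(benzyloxy)-3-methoxybenzylidene]-2-DHB-3-(TIPS-oxymethyl)tetrahydrofuran-4-one F3. Conjugate reduction with [(Ph3P)CuH]6 and the same DBU equilibration then give 22.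

2. Step 8. Slow oxidative addition or palladation at the hindered, electron-rich ortho-alkoxy aryl iodide may let the diazo ester decompose or dimerise before it couples. The fallback sets out from 11 and returns to 12, introducing the two-carbon unit without the diazo group and adding nitrogen afterwards. Negishi-type coupling of 11 with the Reformatsky reagent bromo(2-methoxy-2-oxoethyl)zinc F4 (from methyl bromoacetate and zinc; Pd(PPh3)4, THF, 50 °C) gives the arylacetate methyl 2-{2-(BMB-oxy)-5-[(1S,2R)-1-(BMB-oxy)-2-(TIPS-oxymethyl)but-3-en-1-yl]-3-methoxyphenyl}acetate F5. Regitz diazo transfer (4-acetamidobenzenesulfonyl azide, DBU, MeCN) then gives 12.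

3. Step 6. The bulky γ-(silyloxymethyl) reagent may react so slowly that the uncatalysed background reaction erodes facial selectivity, or the sense of induction may be opposite to the one expected. The fallback sets out from 4 and returns to 10, replacing catalyst control by auxiliary control in an Evans aldol reaction. (S)-4-Benzyl-3-[(E)-but-2-enoyl]-1,3-oxazolidin-2-one F6 (from (S)-4-benzyl-1,3-oxazolidin-2-one, n-BuLi and crotonyl chloride) is converted into its boron dienolate (Bu2BOTf, Et3N, CH2Cl2, −78 °C) and adds to 4 through its α-carbon to give the syn α-vinyl aldol adduct (4S)-4-benzyl-3-{(2S)-2-[(S)-[4-(BMB-oxy)-3-iodo-5-methoxyphenyl](hydroxy)methyl]but-3-enoyl}-1,3-oxazolidin-2-one F7. LiBH4 (THF, MeOH, 0 °C) removes the auxiliary reductively to give the diol (1S,2R)-1-[4-(BMB-oxy)-3-iodo-5-methoxyphenyl]-2-ethenylpropane-1,3-diol F8, in which the former syn hydroxyl/vinyl relationship is the required anti hydroxyl/hydroxymethyl relationship. Selective silylation of the primary hydroxyl (TIPSCl, imidazole, CH2Cl2) gives 10.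

**Further compounds**

F1 | step 15 | (3R,4S)-1-bromo-4-DHB-4-(BMB-oxy)-3-(TIPS-oxymethyl)butan-2-one | COc1cc(CO[C@H](c3cc(OC)c4c(c3)[C@H](CO[Si](C(C)C)(C(C)C)C(C)C)[C@H](c3ccc(OCc5ccccc5)c(OC)c3)O4)[C@@H](CO[Si](C(C)C)(C(C)C)C(C)C)C(=O)CBr)ccc1OCc1ccccc1
F2 | step 15 | (2S,3R)-2-DHB-3-(TIPS-oxymethyl)tetrahydrofuran-4-one | C1O[C@H](c3cc(OC)c4c(c3)[C@H](CO[Si](C(C)C)(C(C)C)C(C)C)[C@H](c3ccc(OCc5ccccc5)c(OC)c3)O4)[C@@H](CO[Si](C(C)C)(C(C)C)C(C)C)C1=O
F3 | step 15 | (2S,3R,5Z)-5-[4-(benzyloxy)-3-methoxybenzylidene]-2-DHB-3-(TIPS-oxymethyl)tetrahydrofuran-4-one | COc1cc(/C=C2\O[C@H](c3cc(OC)c4c(c3)[C@H](CO[Si](C(C)C)(C(C)C)C(C)C)[C@H](c3ccc(OCc5ccccc5)c(OC)c3)O4)[C@@H](CO[Si](C(C)C)(C(C)C)C(C)C)C2=O)ccc1OCc1ccccc1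
F4 | step 8 | bromo(2-methoxy-2-oxoethyl)zinc | COC(=O)C[Zn]Br
F5 | step 8 | methyl 2-{2-(BMB-oxy)-5-[(1S,2R)-1-(BMB-oxy)-2-(TIPS-oxymethyl)but-3-en-1-yl]-3-methoxyphenyl}acetate | COc1cc(CO[C@H](c2cc(OC)c(OCc3ccc(OCc4ccccc4)c(OC)c3)c(c2)CC(=O)OC)[C@@H](CO[Si](C(C)C)(C(C)C)C(C)C)C=C)ccc1OCc1ccccc1
F6 | step 6 | (S)-4-benzyl-3-[(E)-but-2-enoyl]-1,3-oxazolidin-2-one | C/C=C/C(=O)N1[C@@H](Cc2ccccc2)COC1=O
F7 | step 6 | (4S)-4-benzyl-3-{(2S)-2-[(S)-[4-(BMB-oxy)-3-iodo-5-methoxyphenyl](hydroxy)methyl]but-3-enoyl}-1,3-oxazolidin-2-one | O[C@H](c1cc(OC)c(OCc2ccc(OCc3ccccc3)c(OC)c2)c(I)c1)[C@@H](C(=O)N1[C@@H](Cc2ccccc2)COC1=O)C=C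
F8 | step 6 | (1S,2R)-1-[4-(BMB-oxy)-3-iodo-5-methoxyphenyl]-2-ethenylpropane-1,3-diol | O[C@H](c1cc(OC)c(OCc2ccc(OCc3ccccc3)c(OC)c2)c(I)c1)[C@@H](CO)C=C
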